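**Plan**
1. Ring B is numbered C1 (carries the CH2 link to aromatic ring A), C2 (enol carbon), C3 (quaternary stereocentre with prenyl and isobutyryl), C4 (enol carbon), C5 (methyl-bearing carbon) and C6 (ketone). After removal of two methoxymethyl (MOM) ethers from ring A, the retrosynthesis cuts C1–C2 and then C5–C6.
2. Enabling feature: ring B is an enolised cyclohexane-1,3,5-trione (C2, C4, C6). C6, C1 and the bridging CH2 are therefore the 3-arylpropanoyl unit of a chroman-2-one (dihydrocoumarin) fused to ring A, and C2–C3–C4–C5 is a β-keto ester that carries an ethyl ketone.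
3. Forward: ring A is made first as its lactone (phloroglucinol, annulation, acylation, prenylation, two MOM ethers) and the acyclic keto ester is made separately. Ring B then closes last in one flask, by Claisen acylation (C5–C6) followed by dianion Dieckmann closure (C1–C2), and acid frees the phenols.
4. Stereochemistry: the single stereocentre C3 stems from a BINAP–ruthenium hydrogenation of a β-keto ester. That carbinol centre steers two chelate-controlled dianion reactions at the α-carbon (prenylation, then aldol) and is then oxidised away; C3 has no hydrogen and cannot epimerise afterwards.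

Key step: step 9

Remark 1: ring B of 19 and 20 is written as the dienol tautomer of the target SMILES, one of the interconverting enol forms of the same trione; the descriptor (S) refers to that tautomer.
Remark 2: all three oxygens of ring A are free phenols in 20, so the phenol that closes the lactone in 12, 15 and 17 leaves no trace in the target. The regiochemistry written is the expected one, and the ring opening in step 7 converges an 8-acyl isomer of 12 onto the same acid 13.

**Route**

Step 1
Reactants: 1 methyl 4-methyl-3-oxopentanoate
Product: 2 methyl (3S)-3-hydroxy-4-methylpentanoate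
Conditions: H2 (50 atm), RuCl2[(R)-BINAP] (cat.), MeOH, 50 °C
Reagents that add atoms: none
Why: Noyori asymmetric hydrogenation of a β-keto ester, in which the (R)-BINAP complex delivers hydrogen to the same face as in its reduction of methyl acetoacetate to the (R)-alcohol, which here is the (3S)-carbinol because isopropyl outranks the CH2CO2Me arm.

Step 2
Reactants: 2 methyl (3S)-3-hydroxy-4-methylpentanoate; 3 prenyl bromide (1-bromo-3-methylbut-2-ene)
Product: 4 methyl (2R,3R)-3-hydroxy-4-methyl-2-(3-methylbut-2-en-1-yl)pentanoate
Conditions: LiN(iPr)2 (2.2 equiv), THF, −78 → −20 °C; prenyl bromide, DMPU, −78 → 0 °C; AcOH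
Reagents that add atoms: prenyl bromide, CC(C)=CCBr
Why: Fráter–Seebach alkylation, in which the alkoxide–enolate dianion is held as a six-membered lithium chelate and the allylic bromide should enter C2 on the face away from the isopropyl group, setting C2 anti to the C3 oxygen (the C3 descriptor changes to R only because the substituted C2 now outranks isopropyl).

Step 3
Reactants: 4 methyl (2R,3R)-3-hydroxy-4-methyl-2-(3-methylbut-2-en-1-yl)pentanoate; 5 propanal
Product: 6 methyl (2R,3R)-3-hydroxy-2-(1-hydroxypropyl)-4-methyl-2-(3-methylbut-2-en-1-yl)pentanoate (both epimers at the hydroxypropyl carbinol carbon)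
Conditions: LiN(iPr)2 (2.5 equiv), THF, −78 → −15 °C; EtCHO, −78 °C; AcOH, −78 °C
Reagents that add atoms: propanal, CCC=O
Why: Aldol addition of the fully substituted Fráter–Seebach dianion, in which propanal should again add on the face opposite the isopropyl group of the chelate so that the quaternary C2 is set by the C3 carbinol centre, while the new hydroxypropyl carbinol centre forms without control and is erased in step 4.

Step 4
Reactants: 6 methyl (2R,3R)-3-hydroxy-2-(1-hydroxypropyl)-4-methyl-2-(3-methylbut-2-en-1-yl)pentanoate
Product: 7 methyl (2R)-2-(2-methylpropanoyl)-2-(3-methylbut-2-en-1-yl)-3-oxopentanoate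
Conditions: Dess–Martin periodinane (3 equiv), CH2Cl2, 0 °C → rt
Reagents that add atoms: none
Why: Dess–Martin oxidation of both secondary alcohols to ketones is mild and spares the alkene, the quaternary α-carbon rules out enolisation or elimination, and the quaternary carbon is left as the only stereocentre with the (R) configuration.

Step 5
Reactants: 8 phloroglucinol (benzene-1,3,5-triol); 9 acrylic acid
Product: 10 5,7-dihydroxychroman-2-one
Conditions: polystyrene–SO3H resin (Amberlyst-15), toluene, reflux, Dean–Stark; 8 in excess
Reagents that add atoms: acrylic acid, C=CC(=O)O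
Why: Acid-catalysed Friedel–Crafts conjugate addition of the electron-rich triol to acrylic acid followed by lactonisation is a known entry to 3,4-dihydrocoumarins, the symmetry of 8 allows only one product, and an excess of 8 should hold back a second annulation.

Step 6
Reactants: 10 5,7-dihydroxychroman-2-one; 11 isobutyryl chloride (2-methylpropanoyl chloride)
Product: 12 5,7-dihydroxy-6-(2-methylpropanoyl)chroman-2-one
Conditions: AlCl3 (4 equiv), PhNO2–CH2Cl2, 0 → 50 °C; cold dilute HCl work-up
Reagents that add atoms: isobutyryl chloride, CC(C)C(Cl)=O
Why: Friedel–Crafts acylation of a phloroglucinol-type ring, expected at C6 because that carbon lies between the two free hydroxyls and para to the weakly donating lactone oxygen and its ketone is then held by hydrogen bonds from both sides.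

Step 7
Reactants: 12 5,7-dihydroxy-6-(2-methylpropanoyl)chroman-2-one; 3 prenyl bromide
Product: 15 5,7-dihydroxy-6-(2-methylpropanoyl)-8-(3-methylbut-2-en-1-yl)chroman-2-one, via ring-opened hydroxy acid 13 (not isolated), via prenylated hydroxy acid 14 (not isolated)
Conditions: KOH (10% aq.), prenyl bromide, 0 °C; HCl to pH 3, extraction; EDC·HCl, CH2Cl2–THF, 0 °C → rt
Reagents that add atoms: prenyl bromide, CC(C)=CCBr
Why: C-alkylation of an acylphloroglucinol phenolate by prenyl bromide in aqueous alkali attacks the only free ring carbon of the saponified lactone, and carbodiimide lactonisation should then close the six-membered ring through the more acidic, non-chelated hydroxyl para to the ketone in preference to the hydrogen-bonded ortho hydroxyl.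

Step 8
Reactants: 15 5,7-dihydroxy-6-(2-methylpropanoyl)-8-(3-methylbut-2-en-1-yl)chroman-2-one; 16 chloromethyl methyl ether
Product: 17 5,7-bis(methoxymethoxy)-6-(2-methylpropanoyl)-8-(3-methylbut-2-en-1-yl)chroman-2-one
Conditions: MOMCl (5 equiv), iPr2NEt (6 equiv), Bu4NI (cat.), CH2Cl2, 0 °C → reflux
Reagents that add atoms: chloromethyl methyl ether, COCCl
Why: Williamson-type etherification of both phenols with chloromethyl methyl ether and a hindered amine, run with excess reagent, iodide catalysis and warming because both hydroxyls are hydrogen-bonded to the ketone, while the non-nucleophilic base leaves the aryl lactone intact.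

Step 9
Reactants: 7 methyl (2R)-2-(2-methylpropanoyl)-2-(3-methylbut-2-en-1-yl)-3-oxopentanoate; 17 5,7-bis(methoxymethoxy)-6-(2-methylpropanoyl)-8-(3-methylbut-2-en-1-yl)chroman-2-one
Product: 19 (4S)-3,5-dihydroxy-6-{[2-hydroxy-4,6-bis(methoxymethoxy)-5-(2-methylpropanoyl)-3-(3-methylbut-2-en-1-yl)phenyl]methyl}-2-methyl-4-(2-methylpropanoyl)-4-(3-methylbut-2-en-1-yl)cyclohexa-2,5-dien-1-one, via phenol diketone 18 (not isolated)
Conditions: LiN(SiMe3)2 (2.2 equiv), THF, −78 °C; add 17, −78 → −30 °C; LiN(iPr)2 (4 equiv), −78 → 0 °C; AcOH, −78 °C
Reagents that add atoms: none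
Why: LiN(SiMe3)2 removes a proton from the CH2 of the ethyl ketone of 7 (the isopropyl CH is tertiary and slower, the quaternary carbon has none), and this enolate adds to the aryl ester carbonyl of lactone 17 and expels the ring A phenoxide, which forms C5–C6 and leaves diketone 18 as its lithium diketonate. LiN(iPr)2 then removes a proton from C1, the CH2 next to C6, and this terminal carbanion of the diketone dianion attacks the methyl ester in a 6-exo-trig Dieckmann closure that forms C1–C2 and ring B, made irreversible by loss of methoxide and deprotonation of the trione. The closest known reactions are the opening of dihydrocoumarins by ketone or ester enolates (a crossed Claisen with an aryl ester) and the acylation of β-diketone dianions by esters to give 1,3,5-triketones. No stereocentre is formed, and the quaternary carbon, having no hydrogen, keeps the configuration set in step 3. The step needs C-acylation to outrun proton transfer from the lactone CH2 and the Dieckmann closure to win over the reversible aldol of C1 onto the isobutyryl ketone; the electrophilic aryl ester, the low temperature, excess amide base (the two isopropyl ketones also consume it) and the stable trione enolate, which also shields the product from retro-Claisen loss of an acyl group, are expected to secure this.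

Step 10
Reactants: 19 (the bis-MOM ether of the target)
Product: 20 (4S)-3,5-dihydroxy-2-methyl-4-(2-methylpropanoyl)-4-(3-methylbut-2-en-1-yl)-6-{[2,4,6-trihydroxy-3-(2-methylpropanoyl)-5-(3-methylbut-2-en-1-yl)phenyl]methyl}cyclohexa-2,5-dien-1-one (CNP0191741.1)
Conditions: HCl (3 M aq.), MeOH, rt
Reagents that add atoms: none
Why: Acid-catalysed acetal exchange with methanol should remove both MOM ethers, which sit ortho to the aryl ketone and are labile, under conditions mild enough to leave the prenyl groups, the enols and the non-epimerisable quaternary carbon unchanged.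

**Compound list**
1 | methyl 4-methyl-3-oxopentanoate | COC(=O)CC(=O)C(C)C | starting material
2 | methyl (3S)-3-hydroxy-4-methylpentanoate | COC(=O)C[C@H](O)C(C)C | intermediate
3 | prenyl bromide (1-bromo-3-methylbut-2-ene) | CC(C)=CCBr | starting material
4 | methyl (2R,3R)-3-hydroxy-4-methyl-2-(3-methylbut-2-en-1-yl)pentanoate | COC(=O)[C@H](CC=C(C)C)[C@H](O)C(C)C | intermediate
5 | propanal | CCC=O | starting material
6 | methyl (2R,3R)-3-hydroxy-2-(1-hydroxypropyl)-4-methyl-2-(3-methylbut-2-en-1-yl)pentanoate, both epimers at the hydroxypropyl carbinol carbon | COC(=O)[C@](CC=C(C)C)(C(O)CC)[C@H](O)C(C)C | intermediate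
7 | methyl (2R)-2-(2-methylpropanoyl)-2-(3-methylbut-2-en-1-yl)-3-oxopentanoate | COC(=O)[C@@](CC=C(C)C)(C(=O)C(C)C)C(=O)CC | intermediate
8 | phloroglucinol (benzene-1,3,5-triol) | Oc1cc(O)cc(O)c1 | starting material
9 | acrylic acid | C=CC(=O)O | starting material
10 | 5,7-dihydroxychroman-2-one | O=C1CCc2c(O)cc(O)cc2O1 | intermediate
11 | isobutyryl chloride (2-methylpropanoyl chloride) | CC(C)C(Cl)=O | starting material
12 | 5,7-dihydroxy-6-(2-methylpropanoyl)chroman-2-one | CC(C)C(=O)c1c(O)cc2OC(=O)CCc2c1O | intermediate
13 | 3-[2,4,6-trihydroxy-3-(2-methylpropanoyl)phenyl]propanoic acid (not isolated) | CC(C)C(=O)c1c(O)cc(O)c(CCC(=O)O)c1O | intermediate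
14 | 3-[2,4,6-trihydroxy-3-(2-methylpropanoyl)-5-(3-methylbut-2-en-1-yl)phenyl]propanoic acid (not isolated) | CC(C)=CCc1c(O)c(CCC(=O)O)c(O)c(C(=O)C(C)C)c1O | intermediate
15 | 5,7-dihydroxy-6-(2-methylpropanoyl)-8-(3-methylbut-2-en-1-yl)chroman-2-one | CC(C)=CCc1c2OC(=O)CCc2c(O)c(C(=O)C(C)C)c1O | intermediate
16 | chloromethyl methyl ether | COCCl | starting material
17 | 5,7-bis(methoxymethoxy)-6-(2-methylpropanoyl)-8-(3-methylbut-2-en-1-yl)chroman-2-one | CC(C)=CCc1c2OC(=O)CCc2c(OCOC)c(C(=O)C(C)C)c1OCOC | intermediate
18 | methyl (2S)-7-[2-hydroxy-4,6-bis(methoxymethoxy)-5-(2-methylpropanoyl)-3-(3-methylbut-2-en-1-yl)phenyl]-4-methyl-2-(2-methylpropanoyl)-2-(3-methylbut-2-en-1-yl)-3,5-dioxoheptanoate, C4 unassigned and enolisable (not isolated) | CC(C)=CCc1c(O)c(CCC(=O)C(C)C(=O)[C@](CC=C(C)C)(C(=O)C(C)C)C(=O)OC)c(OCOC)c(C(=O)C(C)C)c1OCOC | intermediate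
19 | (4S)-3,5-dihydroxy-6-{[2-hydroxy-4,6-bis(methoxymethoxy)-5-(2-methylpropanoyl)-3-(3-methylbut-2-en-1-yl)phenyl]methyl}-2-methyl-4-(2-methylpropanoyl)-4-(3-methylbut-2-en-1-yl)cyclohexa-2,5-dien-1-one | CC(C)=CCc1c(O)c(CC2=C(O)[C@@](CC=C(C)C)(C(=O)C(C)C)C(O)=C(C)C2=O)c(OCOC)c(C(=O)C(C)C)c1OCOC | intermediate
20 | (4S)-3,5-dihydroxy-2-methyl-4-(2-methylpropanoyl)-4-(3-methylbut-2-en-1-yl)-6-{[2,4,6-trihydroxy-3-(2-methylpropanoyl)-5-(3-methylbut-2-en-1-yl)phenyl]methyl}cyclohexa-2,5-dien-1-one | CC(C)=CCc1c(O)c(CC2=C(O)[C@@](CC=C(C)C)(C(=O)C(C)C)C(O)=C(C)C2=O)c(O)c(C(=O)C(C)C)c1O | target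

**Step count and risks**

Total steps: 10. Longest linear sequence: 6 steps (steps 5–10, or equally steps 1–4, 9 and 10).

Steps most likely to fail:

Step 9. Proton transfer from the lactone CH2 to the enolate or the amide base, with ketene-type opening of the lactone, may outpace C-acylation. The triacylated quaternary carbon may also shed an acyl group by retro-Claisen attack, and the isopropyl ketones may consume base so that the second deprotonation at C1 stays incomplete. The fallback makes the C5–C6 bond by aldol addition and oxidation instead of Claisen acylation; it sets out from 17 and 7 and returns at 18. Reduction of 17 with iBu2AlH (1.05 equiv, CH2Cl2, −78 °C; the aryl ketone is shielded by two ortho substituents) should give the lactol 5,7-bis(methoxymethoxy)-6-(2-methylpropanoyl)-8-(3-methylbut-2-en-1-yl)chroman-2-ol F1. Its lithium salt, in equilibrium with the open phenoxide aldehyde, is added at −78 °C to the lithium enolate of 7 (LiN(SiMe3)2, THF) and quenched cold. This should give the β-hydroxy ketone methyl (2S)-5-hydroxy-7-[2-hydroxy-4,6-bis(methoxymethoxy)-5-(2-methylpropanoyl)-3-(3-methylbut-2-en-1-yl)phenyl]-4-methyl-2-(2-methylpropanoyl)-2-(3-methylbut-2-en-1-yl)-3-oxoheptanoate F2 as a mixture at C4 and C5. Dess–Martin oxidation of the carbinol then gives diketone 18 as an isolated compound, and 18 is closed to 19 with LiN(iPr)2 as in the second stage of step 9.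

Step 3. The hindered, fully substituted dianion may deprotonate propanal instead of adding to it, the aldolate may revert on warming or work-up, and facial selectivity at the new quaternary carbon may erode. The fallback brings in the propanoyl arm at the ketone oxidation level by C-acylation instead of aldol addition; it sets out from 4 and returns at 7. The same dianion of 4 is treated with N-methoxy-N-methylpropanamide (THF, −78 → −10 °C), whose chelated tetrahedral adduct is neither enolised nor reversible. This should give methyl (2S,3R)-3-hydroxy-4-methyl-2-(3-methylbut-2-en-1-yl)-2-propanoylpentanoate F3, with the same spatial arrangement as in 6 (the descriptor changes because the ketone outranks the carbinol arm). A single Dess–Martin oxidation of the remaining alcohol then gives 7.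

Step 7. O-alkylation, geminal double prenylation with loss of aromaticity, or lactone closure through the chelated hydroxyl may compete with mono-C-prenylation and the intended ring closure. The fallback introduces the prenyl group without opening the lactone; it sets out from 12 and returns at 15. Lewis-acid Friedel–Crafts alkylation of 12 with 2-methylbut-3-en-2-ol and BF3·OEt2 in dioxane at room temperature attacks the only free ring position, C8, and gives 15 directly. It makes no compound outside the list (entry F0).

**Further compounds**
F1 | step 9 | 5,7-bis(methoxymethoxy)-6-(2-methylpropanoyl)-8-(3-methylbut-2-en-1-yl)chroman-2-ol | CC(C)=CCc1c2OC(O)CCc2c(OCOC)c(C(=O)C(C)C)c1OCOC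
F2 | step 9 | methyl (2S)-5-hydroxy-7-[2-hydroxy-4,6-bis(methoxymethoxy)-5-(2-methylpropanoyl)-3-(3-methylbut-2-en-1-yl)phenyl]-4-methyl-2-(2-methylpropanoyl)-2-(3-methylbut-2-en-1-yl)-3-oxoheptanoate | CC(C)=CCc1c(O)c(CCC(O)C(C)C(=O)[C@](CC=C(C)C)(C(=O)C(C)C)C(=O)OC)c(OCOC)c(C(=O)C(C)C)c1OCOC
F3 | step 3 | methyl (2S,3R)-3-hydroxy-4-methyl-2-(3-methylbut-2-en-1-yl)-2-propanoylpentanoate | COC(=O)[C@](CC=C(C)C)(C(=O)CC)[C@H](O)C(C)C
F0 | step 7 | none | none
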